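**Plan**

- Retrosynthesis: the two trisubstituted C=C bonds of the prenyl groups are cut first (double cross-metathesis of a 6,8-diallyl compound), then the C6–CH2 and C8–CH2 bonds (allyl groups returned to O5 and O7).
- Enabling feature: in the phloroglucinol ring A, C6 is ortho to O5 and O7, C8 is ortho to O7 and para to O5, and C4a is quaternary. Allyl groups placed on O5 and O7 can therefore only end on C6 and C8. The C4 carbonyl peri to O5 offers a chelation site for Eu(fod)3 (fod = 6,6,7,7,8,8,8-heptafluoro-2,2-dimethyloctane-3,5-dionate).
- Forward order: no ring is built, since the chroman-4-one comes intact with aromadendrin. Allyl is joined to O7, O3 and O4' are capped as MOM ethers, allyl is joined to O5, both allyls are moved to carbon, the MOM groups are removed, and allyl is converted to prenyl last.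
- Stereochemistry: C2 and C3 are bought with natural (2R,3R)-aromadendrin and are only preserved. No step uses strong base, and the 4'-O-MOM and 3-O-MOM groups block the pathways that open ring C.

Key step: step 4

Assumption: (+)-(2R,3R)-aromadendrin (dihydrokaempferol) is available as the single natural enantiomer, so both stereocentres of the target are present from the start.

**Route**

Step 1
Reactants: 1 (2R,3R)-aromadendrin; 2 allyl bromide
Product: 3 (2R,3R)-7-O-allylaromadendrin
Conditions: allyl bromide (1.05 equiv), K2CO3 (1.1 equiv), acetone, rt, Ar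
Reagents that add atoms: allyl bromide (2), C=CCBr
Why: Williamson etherification (SN2) in which the 7-OH, para to the C4 carbonyl and the most acidic hydroxyl, is the only one deprotonated by one equivalent of weak base, while the chelated 5-OH, the less acidic 4'-OH and the alcoholic 3-OH stay protonated and C2/C3 are untouched at room temperature.

Step 2
Reactants: 3 (2R,3R)-7-O-allylaromadendrin; 4 chloromethyl methyl ether
Product: 5 (2R,3R)-7-O-allyl-3,4'-bis-O-(methoxymethyl)aromadendrin
Conditions: MOMCl (3 equiv), iPr2NEt (4 equiv), CH2Cl2, 0 °C → rt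
Reagents that add atoms: chloromethyl methyl ether (4), COCCl
Why: Amine-base MOM etherification should cap the free 4'-phenol and the secondary 3-OH, whereas the 5-OH, held in a hydrogen bond to the C4 carbonyl, is known to stay free under these conditions in 5-hydroxyflavanones and 2-hydroxyaryl ketones.

Step 3
Reactants: 5 (2R,3R)-7-O-allyl-3,4'-bis-O-(methoxymethyl)aromadendrin; 6 allyl alcohol
Product: 7 (2R,3R)-5,7-di-O-allyl-3,4'-bis-O-(methoxymethyl)aromadendrin
Conditions: allyl alcohol (2 equiv), PPh3 (2 equiv), DIAD (2 equiv), THF, 0 °C → rt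
Reagents that add atoms: allyl alcohol (6), C=CCO
Why: Mitsunobu etherification, in which the chelated 5-OH protonates the betaine and is alkylated by the allyloxyphosphonium ion under neutral conditions, as known for 5-O-prenylation of 5-hydroxyflavanones, so the base-induced opening of ring C to a chalcone is avoided.

Step 4
Reactants: 7 (2R,3R)-5,7-di-O-allyl-3,4'-bis-O-(methoxymethyl)aromadendrin
Product: 11 (2R,3R)-6,8-diallyl-3,4'-bis-O-(methoxymethyl)aromadendrin, via C6 dienone 8 (not isolated), via 6-allyl monophenol 9 (not isolated), via C8 dienone 10 (not isolated)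
Conditions: Eu(fod)3 (10 mol %), 1,2-dichlorobenzene, 100 °C, then 175 °C, sealed tube, Ar
Reagents that add atoms: none
Why: Eu(fod)3 (trivalent europium) chelates the C4 carbonyl and O5 and lets the O5 allyl group pass at about 100 °C through a chair-like [3,3] transition state to C6, giving dienone 8, which enolises to monophenol 9; at 175 °C the unchelated O7 allyl ether of 9 makes the same thermal shift to its only free ortho carbon, C8, via dienone 10. The closest known reactions are the europium-catalysed Claisen and Claisen–Cope rearrangements of 5-O-allyl and 5-O-prenyl ethers of 5-hydroxyflavanones and the thermal Claisen rearrangement of 7-allyloxy flavonoids and coumarins. No ring closes, and no lasting stereocentre arises because the sp3 carbons of 8 and 10 become aromatic again on tautomerisation. Only regiocontrol is needed and ring A supplies it: C4a is quaternary, C6 and C8 are the sole open positions ortho or para to O5 and O7, and an allyl group is identical after one or two allylic transpositions, so any other order of the shifts, including an ortho shift to an occupied C6 followed by a Cope relay to C8, would end at the same compound. The MOM ethers at O3 and O4' shut off the α-ketol and quinone methide pathways by which ring C could open, so C2 and C3 should survive the neutral, base-free heating.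

Step 5
Reactants: 11 (2R,3R)-6,8-diallyl-3,4'-bis-O-(methoxymethyl)aromadendrin
Product: 12 (2R,3R)-6,8-diallylaromadendrin
Conditions: HCl (3 M aq)/MeOH (1:4), 50 °C
Reagents that add atoms: none
Why: Acid-catalysed acetal cleavage (transacetalisation to dimethoxymethane) should free O3 and O4' while the side chains are still monosubstituted allyl groups, which do not cyclise onto the neighbouring phenols as prenyl groups could, and the trans-diequatorial C2/C3 centres are stable to dilute acid.

Step 6
Reactants: 12 (2R,3R)-6,8-diallylaromadendrin; 13 2-methyl-2-butene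
Product: 14 6,8-diprenylaromadendrin
Conditions: second-generation Grubbs catalyst (H2IMes)(PCy3)Cl2Ru=CHPh (5 mol %), 2-methyl-2-butene/CH2Cl2 (1:1), 40 °C, sealed tube
Reagents that add atoms: 2-methyl-2-butene (13), CC=C(C)C
Why: Olefin cross-metathesis in which each terminal allyl alkene exchanges its methylene for the isopropylidene of 2-methyl-2-butene with loss of propene; the trisubstituted prenyl alkene is a metathesis-inert sink in the large excess of the partner, and the ruthenium carbene tolerates free phenols and the α-ketol.

**Compound list**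

1 | (2R,3R)-aromadendrin, (2R,3R)-3,5,7-trihydroxy-2-(4-hydroxyphenyl)chroman-4-one | c1c(O)cc2c(c1O)C(=O)[C@H](O)[C@@H](c1ccc(O)cc1)O2 | starting material
2 | allyl bromide | C=CCBr | starting material
3 | (2R,3R)-7-O-allylaromadendrin | c1c(OCC=C)cc2c(c1O)C(=O)[C@H](O)[C@@H](c1ccc(O)cc1)O2 | intermediate
4 | chloromethyl methyl ether (MOMCl) | COCCl | starting material
5 | (2R,3R)-7-O-allyl-3,4'-bis-O-(methoxymethyl)aromadendrin, 5-OH free | c1c(OCC=C)cc2c(c1O)C(=O)[C@H](OCOC)[C@@H](c1ccc(OCOC)cc1)O2 | intermediate
6 | allyl alcohol | C=CCO | starting material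
7 | (2R,3R)-5,7-di-O-allyl-3,4'-bis-O-(methoxymethyl)aromadendrin | c1c(OCC=C)cc2c(c1OCC=C)C(=O)[C@H](OCOC)[C@@H](c1ccc(OCOC)cc1)O2 | intermediate
8 | C6 dienone, keto tautomer of 9 with C5=O and an sp3 C6 carrying H and allyl (C6 epimers, not isolated) | C=CCC1C(OCC=C)=CC2=C(C1=O)C(=O)[C@H](OCOC)[C@@H](c1ccc(OCOC)cc1)O2 | intermediate
9 | (2R,3R)-6-allyl-7-O-allyl-3,4'-bis-O-(methoxymethyl)aromadendrin (not isolated) | C=CCc1c(OCC=C)cc2c(c1O)C(=O)[C@H](OCOC)[C@@H](c1ccc(OCOC)cc1)O2 | intermediate
10 | C8 dienone, keto tautomer of 11 with C7=O and an sp3 C8 carrying H and allyl (C8 epimers, not isolated) | C=CCC=1C(=O)C(CC=C)C2=C(C=1O)C(=O)[C@H](OCOC)[C@@H](c1ccc(OCOC)cc1)O2 | intermediate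
11 | (2R,3R)-6,8-diallyl-3,4'-bis-O-(methoxymethyl)aromadendrin | C=CCc1c(O)c(CC=C)c2c(c1O)C(=O)[C@H](OCOC)[C@@H](c1ccc(OCOC)cc1)O2 | intermediate
12 | (2R,3R)-6,8-diallylaromadendrin | C=CCc1c(O)c(CC=C)c2c(c1O)C(=O)[C@H](O)[C@@H](c1ccc(O)cc1)O2 | intermediate
13 | 2-methyl-2-butene | CC=C(C)C | starting material
14 | 6,8-diprenylaromadendrin, (2R,3R) | CC(C)=CCc1c(O)c(CC=C(C)C)c2c(c1O)C(=O)[C@H](O)[C@@H](c1ccc(O)cc1)O2 | target

**Step count and risks**

Total step count: 6. Longest linear sequence: 6 steps (1 → 3 → 5 → 7 → 11 → 12 → 14).

Steps most likely to fail: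

1. Step 4. The unchelated O7 → C8 shift may stall at a temperature that the MOM ethers and the C2/C3 centres still tolerate, or the new ortho-allylphenols may cyclise on prolonged heating. Fallback, from 9 back to 11: the reaction is stopped after the 100 °C stage and monophenol 9 is isolated. Mitsunobu allylation of its chelated 5-OH (allyl alcohol 6, PPh3, DIAD, THF) should give the 6-allyl-5,7-bis(allyloxy) ether F1. Eu(fod)3 at 100 °C should then send the O5 allyl to the occupied C6, giving the 6,6-diallyl dienone F2. This cannot enolise and should pass one allyl on by a Cope shift to C8, giving the cross-conjugated dienone F3, which tautomerises to the 6,8-diallyl-7-allyloxy phenol F4. The O7 allyl, now only a protecting group, is removed with the zerovalent palladium complex Pd(PPh3)4 and morpholine in THF at rt to give 11. Both C–C bonds are then made through the chelated O5 at low temperature.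

2. Step 2. Site selectivity of the etherification may be lost: the hindered, hydrogen-bonded 3-OH may react too slowly, and forcing it may begin to alkylate the chelated 5-OH. Fallback, from 3 back to 7: one equivalent of MOMCl with iPr2NEt in CH2Cl2 at 0 °C should cap only the free 4'-phenol, giving the 4'-O-methoxymethyl ether F5. Williamson allylation of the 5-OH (allyl bromide 2, K2CO3, DMF, rt) should give the 5,7-di-O-allyl ether F6 with the 3-OH still free. With no phenol left, the 3-OH can be driven to its MOM ether with excess MOMCl, iPr2NEt and nBu4NI in CH2Cl2 at 40 °C, giving 7.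

3. Step 6. The catalyst may be deactivated by the chelating tetraol, 12 may be poorly soluble, or ruthenium hydride species may move the allyl double bonds into conjugation with ring A. Fallback, from 11 back to 14: the metathesis is run on the more soluble bis-MOM ether 11 with the same catalyst and 2-methyl-2-butene to give the 6,8-diprenyl bis-MOM ether F7. The MOM groups are then removed with dilute HCl in MeOH at rt to 40 °C, stopped early to keep the prenyl groups from closing onto the neighbouring phenols, giving 14.

**Further compounds**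

F1 | step 4 | (2R,3R)-6-allyl-5,7-di-O-allyl-3,4'-bis-O-(methoxymethyl)aromadendrin | C=CCc1c(OCC=C)cc2c(c1OCC=C)C(=O)[C@H](OCOC)[C@@H](c1ccc(OCOC)cc1)O2
F2 | step 4 | 6,6-diallyl dienone (C5=O, quaternary C6, 7-allyloxy), not isolated | C=CCC1(CC=C)C(OCC=C)=CC2=C(C1=O)C(=O)[C@H](OCOC)[C@@H](c1ccc(OCOC)cc1)O2
F3 | step 4 | cross-conjugated dienone (C5=O, 6-allyl, 7-allyloxy, sp3 C8 carrying H and allyl), not isolated | C=CCC1=C(OCC=C)C(CC=C)C2=C(C1=O)C(=O)[C@H](OCOC)[C@@H](c1ccc(OCOC)cc1)O2
F4 | step 4 | (2R,3R)-6,8-diallyl-7-O-allyl-3,4'-bis-O-(methoxymethyl)aromadendrin | C=CCc1c(OCC=C)c(CC=C)c2c(c1O)C(=O)[C@H](OCOC)[C@@H](c1ccc(OCOC)cc1)O2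
F5 | step 2 | (2R,3R)-7-O-allyl-4'-O-(methoxymethyl)aromadendrin | c1c(OCC=C)cc2c(c1O)C(=O)[C@H](O)[C@@H](c1ccc(OCOC)cc1)O2
F6 | step 2 | (2R,3R)-5,7-di-O-allyl-4'-O-(methoxymethyl)aromadendrin | c1c(OCC=C)cc2c(c1OCC=C)C(=O)[C@H](O)[C@@H](c1ccc(OCOC)cc1)O2
F7 | step 6 | (2R,3R)-6,8-diprenyl-3,4'-bis-O-(methoxymethyl)aromadendrin | CC(C)=CCc1c(O)c(CC=C(C)C)c2c(c1O)C(=O)[C@H](OCOC)[C@@H](c1ccc(OCOC)cc1)O2
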